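Start in a one-step world where X goes straight to E. There you watch the fraction left, X over X + E, and E passes X the moment it falls under 0.5. In these flasks L stands in the sum as well, so the fraction left becomes X over X + L + E, and E can lead only with that fraction under 0.5.

the same everywhere: Q 0.050 M

| flask | G | remark | time |
|---|---|---|---|
| green | 0.036 M | run made earlier |  |
| ochre | 0.062 M | run made earlier |  |
| violet | 0.056 M | run made earlier |  |
| oak | 0.0500 M |  | 12 min |
| elm | 0.0650 M |  | 12 min |

| run | time / min | Q / % | E / % | L / % | X / % | D / % |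
|---|---|---|---|---|---|---|
| green | 1.00 | 20 | 0 | 0 | 28 | 54 |
| green | 2.00 | 12 | 1 | 2 | 34 | 50 |
| green | 3.00 | 11 | 2 | 3 | 41 | 43 |
| green | 6.00 | 6 | 8 | 1 | 45 | 30 |
| green | 12.0 | 8 | 24 | 3 | 33 | 25 |
| ochre | 2.50 | 9 | 2 | 0 | 57 | 29 |
| ochre | 5.00 | 5 | 8 | 4 | 62 | 17 |
| ochre | 8.00 | 5 | 22 | 6 | 62 | 9 |
| ochre | 10.0 | 4 | 30 | 0 | 55 | 7 |
| ochre | 12.0 | 0 | 39 | 5 | 50 | 3 |
| violet | 1.00 | 15 | 0 | 0 | 42 | 48 |
| violet | 2.00 | 8 | 1 | 4 | 47 | 35 |
| violet | 3.00 | 6 | 4 | 2 | 58 | 28 |
| violet | 6.00 | 6 | 14 | 5 | 60 | 16 |
| violet | 12.0 | 0 | 32 | 2 | 52 | 9 |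

(scatter of a reading: 2 percentage points)

- which of these there is most of at the end, counted by the Q in it, oak (L / D / E / X)
- which of these there is most of at the end, counted by the Q in it, elm (L / D / E / X)
- how much there is at the end of the one of these that leads, in percent of the Q charged: oak
- how much there is at the end of the one of these that leads, in percent of the Q charged: elm

Now turn the question round: for E to lead at 12 min in oak or elm, the fraction left there has to stand under 0.5. At that time the earlier runs read 0.550 in green, 0.532 in ochre and 0.605 in violet, each with the scatter of 2 percentage points in its readings. So I carry their mean, the fraction left of X at that time, 0.562, which stands above the line.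

You still need the amount that has gone through to X + L + E. At 12 min that sum reads 60.0% in green and 86.0% in violet. A straight line between them gives oak 78.2%, and for elm I take ochre's 94.0%. My reckoning is therefore X at 43.9% in oak and 52.8% in elm. In oak, Q + D would hold about 21.8%, less than X.

The forecast names X for oak at 48% and X for elm at 52%: “X leads in both”. Its oak figure stands above mine, its elm figure below.

The flasks give X at 48.3% in oak and X at 53.0% in elm.

    Q ⇌ D (K = 3.10, k = 0.110 s⁻¹)
    Q + G → X (k = 0.620 M⁻¹ s⁻¹)
    L → E (k = 0.0120 s⁻¹)
    X → L (k = 9.90 × 10⁻⁴ s⁻¹)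
    Q + L → J (k = 0.170 M⁻¹ s⁻¹)

In elm at 1.17 min, X was made 6.63 times faster than used up, while Q + G → X ran. By 12.0 min that ratio was 0.272, and X → L, the rate-limiting step towards E, gave X a half-life of 12 min against 0.96 min for L by L → E alone. The fraction left came to 0.586 in oak, where J stood at 2.65%, and 0.573 in elm. In elm's neighbour with 0.20 M of Q, D leads at 47.5%, yet the fraction left is 0.590, with X at 16.4% and E at 10.4%.

(The earlier runs and the new flask were generated by integration with made-up constants; the scatter is artificial.)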